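(The numbers in the tables stem from a simulated flask with made-up constants, noise included.)

Late in a run of this kind the starting material meets the coupling partner that is left, not the partner charged, so I kept books before I extrapolated anything.

| flask | starting material | coupling partner | scavenger | remark | time |
|---|---|---|---|---|---|
| teal | 1 M | 2 equiv | 1.3 equiv | run made earlier |  |
| south-east | 1.0 M | 2.00 equiv | 1.20 equiv |  | 1.0 h |
| north | 1.0 M | 2.00 equiv | 1.60 equiv |  | 1.0 h |

teal run (percent of the starting material charged)

| time / min | starting material / % | mono adduct / % |
|---|---|---|
| 8.00 | 85 | 13 |
| 15.0 | 75 | 21 |
| 25.0 | 60 | 26 |
| 30.0 | 55 | 29 |

(each reading ± 1.5 percentage points)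

- released group is meant together with its idle adduct
- steps thought possible: starting material + coupling partner -> mono adduct + released group; starting material + coupling partner -> other mono adduct + released group; coupling partner + mono adduct -> bis adduct + released group; coupling partner + other mono adduct -> bis adduct + released group; starting material + released group <-> idle adduct; scavenger + released group -> scavenged by-product; mono adduct -> over-reaction product

- part of the starting material that has reacted at the end, south-east
- part of the starting material that has reacted at the end, north
- what raising the equivalents of scavenger from its lowest to its highest value here does to the part of the starting material that has reacted (changes below 5 percentage points count as none) (it falls / it rises / no change)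

Each step to the mono adduct, the other mono adduct or the bis adduct spends one coupling partner and frees one released group. My ledger for the teal run at 30.0 min read: 55 % of the starting material left, 29 % as mono adduct, and an unread 16.0 %, which I booked half as other mono adduct and half as bis adduct. That was my assumption, not a reading, and it booked nothing as idle adduct or over-reaction product. With 45.0 % reacted, the partner spent per starting material reacted came to

spending ratio = 1.18

Taking the mean partner as the charge less half of what was spent gave 1.74 M for the teal run, and so

ln(charged / left) / (mean partner × time) = 0.0115 M⁻¹ min⁻¹

This is the consumption constant, an apparent second-order rate constant read from the teal run. I then went round for south-east, keeping the spending ratio of the teal run and putting each answer back into the mean partner: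

first round, teal's mean partner: 69.8 % reacted
second round, mean partner 1.59 M: 66.6 % reacted
third round, mean partner 1.61 M: 67.0 % reacted

The released group freed equals the partner spent, by this reckoning 0.789 M in south-east, which is less than the 1.20 M of scavenger charged there. The teal run's 1.3 equiv also lies between the charges of south-east and north. So I kept the constant for both flasks and expected 67.0 % in each.

The forecast gave 66 % for south-east, a little below my figure, 67 % for north and no change, holding that “the scavenger never runs out”. The simulation gave 65.8 % in south-east and 65.7 % in north, a shift of −0.068 percentage points, so no change.

    starting material + coupling partner → mono adduct + released group (k = 1.50 × 10⁻⁴ M⁻¹ s⁻¹)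
    starting material + coupling partner → other mono adduct + released group (k = 5.00 × 10⁻⁵ M⁻¹ s⁻¹)
    coupling partner + mono adduct → bis adduct + released group (k = 9.30 × 10⁻⁵ M⁻¹ s⁻¹)
    coupling partner + other mono adduct → bis adduct + released group (k = 3.00 × 10⁻⁴ M⁻¹ s⁻¹)
    starting material + released group ⇌ idle adduct, settled at all times (K = 0.960 M⁻¹)
    scavenger + released group → scavenged by-product (k = 0.0490 M⁻¹ s⁻¹)
    mono adduct → over-reaction product (k = 2.70 × 10⁻⁷ s⁻¹)

In south-east at 0.378 h the scavenger had a half-life of 0.57 h by its own step, shorter than the 2.1 h of the coupling partner by the step to mono adduct. At 1.00 h that flask held 0.00832 M of released group beside 0.859 M of scavenged by-product, with 28 % of the scavenger left. A neighbouring flask, south-east read at 40 min, goes through the same constant: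

first round: 54.9 % reacted
second round, mean partner 1.68 M: 53.7 % reacted

The computed neighbouring flask stands at 54.2 %.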